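**Retrosynthetic overview**

1. Target ⇐ cleavage of three allyl ethers ⇐ twofold SNAr (C5–O and C7–O) on a 6-acyl-5,7-difluorochromane ⇐ C6–C(=O) bond from C6-lithiated 5,7-difluoro-2,2-dimethylchromane and a ring-B Weinreb amide.
2. 5,7-Difluoro-2,2-dimethylchromane ⇐ one-pot annulation: C3–C4 bond by opening 2,2-dimethyloxirane with 2,4,6-trifluorobenzylmagnesium bromide, then ring closure O1–C8a by SNAr of the tertiary alkoxide so formed.
3. Enabling feature: the three oxygens of ring A (O1 on C8a, OH on C5, OH on C7) sit on alternate carbons, so ring A can be bought as a 2,4,6-trifluorophenyl ring. Its C–F carbons are mutually meta (the strongest SNAr activation by fluorine), and the two C–F carbons ortho to the side chain (future C5 and C8a) are mirror images, so closure at O1–C8a has a single outcome. The two fluorines left over flank C6 (site-specific lithiation and acylation) and end up ortho to the new ketone (exchange for oxygen).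
4. Ring B: methyl 3-(4-hydroxyphenyl)propanoate → ortho-iodination → O-allylation → iodine–magnesium exchange and prenylation → Weinreb amide.
5. Ring order: rings A and B are bought as benzene rings; the pyran ring is the only ring made and is closed first.

Key step: step 1

Remark: the target has no stereocentre and its only alkene carries two identical methyl groups, so no stereochemical control is needed; 2,4,6-trifluorobenzyl bromide, 2,2-dimethyloxirane and methyl 3-(4-hydroxyphenyl)propanoate are assumed to be purchased.

**Route**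

Step 1
Reactants: 1 2,4,6-trifluorobenzyl bromide; 2 2,2-dimethyloxirane
Product: 6 5,7-difluoro-2,2-dimethylchromane, via benzylic Grignard reagent 3 (not isolated), via bromomagnesium alkoxide 4 (not isolated), via potassium alkoxide 5 (not isolated)
Conditions: Mg turnings, 2-MeTHF, 0 °C (slow addition of 1); CuI (5 mol%), 2, −20 → 0 °C; then KOt-Bu (1.5 equiv), NMP, 70 °C; H2O work-up
Reagents that add atoms: none
Why: Magnesium insertion gives the benzylic Grignard reagent 3, which under CuI catalysis opens 2,2-dimethyloxirane at its unsubstituted CH2 carbon (SN2 epoxide opening, the known route from benzylmagnesium halides to 2-methyl-4-arylbutan-2-ols) and thereby makes the C3–C4 bond and the tertiary alkoxide 4 in one event. KOt-Bu in NMP frees it from magnesium as the potassium alkoxide 5, whose oxygen adds to the neighbouring C–F carbon and expels fluoride through a Meisenheimer intermediate (addition–elimination SNAr), which forms the O1–C8a bond; the closest known reaction type is the base-mediated cyclisation of 3-(2-fluoroaryl)propanols to chromanes, here run in the same flask as the epoxide opening. The pyran ring closes as a six-membered ring by attack of the tethered oxygen on an sp2 ring carbon, 6-exo-trig when counted on the C8–C8a π bond that takes up the charge. No stereocentre is formed. The step needs site selectivity between the two ortho C–F carbons, preference of the tethered alkoxide over tert-butoxide, and a stop after one substitution: the first is settled by symmetry (the two ortho fluorines of the 2,4,6-trifluorophenyl ring are mirror images, so either closure gives 6), the second by intramolecular six-ring delivery against a bulky external base, and the third because the new ring oxygen donates into exactly the carbons (C4a, C6, C8) that would carry the charge in a second Meisenheimer intermediate and so deactivates C5–F and C7–F. Reactivity without a carbonyl activator comes from the fluorine pattern itself, since every C–F carbon of 5 has two meta fluorines that stabilise the anionic σ-complex inductively.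

Step 2
Reactants: 7 methyl 3-(4-hydroxyphenyl)propanoate
Product: 8 methyl 3-(4-hydroxy-3-iodophenyl)propanoate
Conditions: NIS (1.0 equiv), p-TsOH·H2O (10 mol%), MeCN, 0 °C → rt
Reagents that add atoms: N-iodosuccinimide, O=C1CCC(=O)N1I
Why: Electrophilic aromatic iodination, in which the phenol directs ortho (para is blocked by the side chain) and one equivalent of NIS with catalytic acid should stop at the mono-iodide.

Step 3
Reactants: 8 methyl 3-(4-hydroxy-3-iodophenyl)propanoate
Product: 9 methyl 3-[3-iodo-4-(prop-2-en-1-yloxy)phenyl]propanoate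
Conditions: allyl bromide (1.2 equiv), K2CO3, acetone, reflux
Reagents that add atoms: allyl bromide (3-bromoprop-1-ene), C=CCBr
Why: Williamson ether synthesis of the phenoxide with a reactive allylic bromide; the allyl ether masks the phenol against the organometallic steps and is removed in step 8.

Step 4
Reactants: 9 methyl 3-[3-iodo-4-(prop-2-en-1-yloxy)phenyl]propanoate
Product: 11 methyl 3-[3-(3-methylbut-2-en-1-yl)-4-(prop-2-en-1-yloxy)phenyl]propanoate, via arylmagnesium chloride 10 (not isolated)
Conditions: i-PrMgCl·LiCl (1.1 equiv), THF, −20 °C; then CuI (10 mol%), prenyl bromide (1.3 equiv), −20 → 0 °C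
Reagents that add atoms: prenyl bromide (1-bromo-3-methylbut-2-ene), CC(C)=CCBr
Why: Iodine–magnesium exchange of the Knochel type is fast at an iodide ortho to an alkoxy group and tolerates the methyl ester at −20 °C, and the copper-catalysed allylic substitution of the arylmagnesium on prenyl bromide should occur at the unsubstituted CH2 terminus (SN2) because attack at the disubstituted terminus would build a quaternary carbon next to an ortho-substituted arene.

Step 5
Reactants: 11 methyl 3-[3-(3-methylbut-2-en-1-yl)-4-(prop-2-en-1-yloxy)phenyl]propanoate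
Product: 12 N-methoxy-N-methyl-3-[3-(3-methylbut-2-en-1-yl)-4-(prop-2-en-1-yloxy)phenyl]propanamide
Conditions: MeNH(OMe)·HCl (1.5 equiv), i-PrMgCl (3.0 equiv), THF, −20 → 0 °C; 1 M aq. HCl work-up
Reagents that add atoms: N,O-dimethylhydroxylamine hydrochloride, CNOC.Cl
Why: Weinreb amide formation by aminolysis of the ester with the chloromagnesium amide made in the flask from the hydroxylamine salt and i-PrMgCl; the ethers and both alkenes are inert to it.

Step 6
Reactants: 6 5,7-difluoro-2,2-dimethylchromane; 12 N-methoxy-N-methyl-3-[3-(3-methylbut-2-en-1-yl)-4-(prop-2-en-1-yloxy)phenyl]propanamide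
Product: 15 1-(5,7-difluoro-2,2-dimethylchroman-6-yl)-3-[3-(3-methylbut-2-en-1-yl)-4-(prop-2-en-1-yloxy)phenyl]propan-1-one, via aryllithium 13 (not isolated), via tetrahedral lithium adduct 14 (not isolated)
Conditions: n-BuLi (1.05 equiv), THF, −78 °C, 1 h; then 12, −78 °C; then 1 M aq. HCl, −78 → 0 °C
Reagents that add atoms: none
Why: Directed ortho-lithiation followed by Weinreb ketone synthesis: C6–H is the only hydrogen flanked by two C–F bonds and therefore the most acidic (C8–H has one fluorine and one oxygen neighbour), the aryllithium is held at −78 °C so that LiF is not lost, and the chelated tetrahedral adduct releases the ketone only on work-up, which prevents a second addition.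

Step 7
Reactants: 15 1-(5,7-difluoro-2,2-dimethylchroman-6-yl)-3-[3-(3-methylbut-2-en-1-yl)-4-(prop-2-en-1-yloxy)phenyl]propan-1-one
Product: 17 1-[2,2-dimethyl-5,7-bis(prop-2-en-1-yloxy)chroman-6-yl]-3-[3-(3-methylbut-2-en-1-yl)-4-(prop-2-en-1-yloxy)phenyl]propan-1-one, via monoallyloxy monofluoro ketone 16 (not isolated)
Conditions: allyl alcohol (10 equiv), NaH (3 equiv), THF/DMPU (4:1), 0 → 60 °C
Reagents that add atoms: allyl alcohol (prop-2-en-1-ol), C=CCO
Why: Twofold addition–elimination SNAr: both C–F carbons are ortho to the new ketone, which takes up the negative charge of each Meisenheimer intermediate, the ring oxygens already present are meta to the reacting carbons and so do not deactivate them, and the excess of allyl alcohol keeps the ketone largely un-enolised.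

Step 8
Reactants: 17 1-[2,2-dimethyl-5,7-bis(prop-2-en-1-yloxy)chroman-6-yl]-3-[3-(3-methylbut-2-en-1-yl)-4-(prop-2-en-1-yloxy)phenyl]propan-1-one
Product: 18 1-(5,7-dihydroxy-2,2-dimethylchroman-6-yl)-3-[4-hydroxy-3-(3-methylbut-2-en-1-yl)phenyl]propan-1-one
Conditions: Pd(PPh3)4 (5 mol%), morpholine (15 equiv), THF, rt → 40 °C, argon
Reagents that add atoms: none
Why: Tsuji–Trost deallylation: zerovalent palladium ionises each aryl allyl ether to a π-allylpalladium phenoxide pair and the large excess of morpholine traps the allyl unit irreversibly, so the three phenols are released under neutral conditions that leave the prenyl alkene, the ketone and the acid-sensitive ortho-prenylphenol untouched and keep the electron-rich C8 from being C-allylated.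

**Compound list**

1 | 2,4,6-trifluorobenzyl bromide | Fc1cc(F)c(CBr)c(F)c1 | starting material
2 | 2,2-dimethyloxirane | CC1(C)CO1 | starting material
3 | (2,4,6-trifluorobenzyl)magnesium bromide | Fc1cc(F)c(C[Mg]Br)c(F)c1 | intermediate
4 | bromomagnesium 2-methyl-4-(2,4,6-trifluorophenyl)butan-2-olate | CC(C)(CCc1c(F)cc(F)cc1F)O[Mg]Br | intermediate
5 | potassium 2-methyl-4-(2,4,6-trifluorophenyl)butan-2-olate | CC(C)(CCc1c(F)cc(F)cc1F)[O-].[K+] | intermediate
6 | 5,7-difluoro-2,2-dimethylchromane (5,7-difluoro-2,2-dimethyl-3,4-dihydro-2H-1-benzopyran) | CC1(C)CCc2c(F)cc(F)cc2O1 | intermediate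
7 | methyl 3-(4-hydroxyphenyl)propanoate | COC(=O)CCc1ccc(O)cc1 | starting material
8 | methyl 3-(4-hydroxy-3-iodophenyl)propanoate | COC(=O)CCc1ccc(O)c(I)c1 | intermediate
9 | methyl 3-[3-iodo-4-(prop-2-en-1-yloxy)phenyl]propanoate | COC(=O)CCc1ccc(OCC=C)c(I)c1 | intermediate
10 | methyl 3-[3-(chloromagnesio)-4-(prop-2-en-1-yloxy)phenyl]propanoate (LiCl complex) | COC(=O)CCc1ccc(OCC=C)c([Mg]Cl)c1 | intermediate
11 | methyl 3-[3-(3-methylbut-2-en-1-yl)-4-(prop-2-en-1-yloxy)phenyl]propanoate | COC(=O)CCc1ccc(OCC=C)c(CC=C(C)C)c1 | intermediate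
12 | N-methoxy-N-methyl-3-[3-(3-methylbut-2-en-1-yl)-4-(prop-2-en-1-yloxy)phenyl]propanamide | CON(C)C(=O)CCc1ccc(OCC=C)c(CC=C(C)C)c1 | intermediate
13 | (5,7-difluoro-2,2-dimethylchroman-6-yl)lithium | [Li]c1c(F)cc2c(c1F)CCC(C)(C)O2 | intermediate
14 | lithium 1-(5,7-difluoro-2,2-dimethylchroman-6-yl)-1-[methoxy(methyl)amino]-3-[3-(3-methylbut-2-en-1-yl)-4-(prop-2-en-1-yloxy)phenyl]propan-1-olate (racemic) | CON(C)C([O-])(CCc1ccc(OCC=C)c(CC=C(C)C)c1)c1c(F)cc2c(c1F)CCC(C)(C)O2.[Li+] | intermediate
15 | 1-(5,7-difluoro-2,2-dimethylchroman-6-yl)-3-[3-(3-methylbut-2-en-1-yl)-4-(prop-2-en-1-yloxy)phenyl]propan-1-one | CC(C)=CCc1cc(CCC(=O)c2c(F)cc3c(c2F)CCC(C)(C)O3)ccc1OCC=C | intermediate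
16 | 1-[5-fluoro-2,2-dimethyl-7-(prop-2-en-1-yloxy)chroman-6-yl]-3-[3-(3-methylbut-2-en-1-yl)-4-(prop-2-en-1-yloxy)phenyl]propan-1-one (the less hindered C7–F is assumed to react first; the other order converges on 17) | CC(C)=CCc1cc(CCC(=O)c2c(OCC=C)cc3c(c2F)CCC(C)(C)O3)ccc1OCC=C | intermediate
17 | 1-[2,2-dimethyl-5,7-bis(prop-2-en-1-yloxy)chroman-6-yl]-3-[3-(3-methylbut-2-en-1-yl)-4-(prop-2-en-1-yloxy)phenyl]propan-1-one | CC(C)=CCc1cc(CCC(=O)c2c(OCC=C)cc3c(c2OCC=C)CCC(C)(C)O3)ccc1OCC=C | intermediate
18 | 1-(5,7-dihydroxy-2,2-dimethylchroman-6-yl)-3-[4-hydroxy-3-(3-methylbut-2-en-1-yl)phenyl]propan-1-one | CC(C)=CCc1cc(CCC(=O)c2c(O)cc3c(c2O)CCC(C)(C)O3)ccc1O | target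

**Summary**

Total step count: 8. Longest linear sequence: 7 steps (steps 2, 3, 4, 5, 6, 7 and 8, from methyl 3-(4-hydroxyphenyl)propanoate).

Steps most likely to fail:

1. Step 1. The benzylic halide may homocouple during magnesium insertion, and the alkoxide may stay bound to magnesium so that the ring closure stalls. The fallback avoids any benzylic organometallic and separates chain building from ring closure; it sets out from 1 and comes back at 6. Compound 1 is coupled with CH2=C(CH3)CH2MgCl (THF, 0 °C) to give 2-methyl-4-(2,4,6-trifluorophenyl)but-1-ene F1. Mukaiyama hydration (Co(acac)2 cat., PhSiH3, O2, i-PrOH) should give 2-methyl-4-(2,4,6-trifluorophenyl)butan-2-ol F2. Its sodium alkoxide (NaH, DMF, 80 °C) should then close the O1–C8a bond by the same SNAr as a separate step and give 6.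

2. Step 7. Enolisation of the ketone, or twisting of the carbonyl out of the ring plane once one ortho position carries an allyloxy group, may stall the second fluoride exchange; the alkoxide may also attack the carbonyl and split off the aryl group. The fallback moves both exchanges to a non-enolisable aldehyde and builds the ketone afterwards; it sets out from 6 and 11 and comes back at 17. Compound 6 is lithiated as in step 6 and quenched with DMF to give 5,7-difluoro-2,2-dimethylchromane-6-carbaldehyde F3. Allyl alcohol/NaH (THF, rt → 50 °C) should give 2,2-dimethyl-5,7-bis(prop-2-en-1-yloxy)chromane-6-carbaldehyde F4. The lithium enolate of ester 11 (LiN(i-Pr)2, THF, −78 °C) should add to F4 to give the aldol adduct methyl 3-[2,2-dimethyl-5,7-bis(prop-2-en-1-yloxy)chroman-6-yl]-3-hydroxy-2-{[3-(3-methylbut-2-en-1-yl)-4-(prop-2-en-1-yloxy)phenyl]methyl}propanoate F5 as a diastereomer mixture of no consequence. Dess–Martin periodinane should give the β-keto ester methyl 3-[2,2-dimethyl-5,7-bis(prop-2-en-1-yloxy)chroman-6-yl]-3-oxo-2-{[3-(3-methylbut-2-en-1-yl)-4-(prop-2-en-1-yloxy)phenyl]methyl}propanoate F6. Krapcho demethoxycarbonylation (LiCl, DMSO/H2O, 130 °C) should then give 17.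

3. Step 6. The hindered, weakly nucleophilic aryllithium may deprotonate the Weinreb amide at its α-carbon instead of adding, or lose LiF to an aryne before it has added. The fallback uses a more electrophilic partner at a lower oxidation level; it sets out from 12 (with 13 made from 6 as before) and comes back at 15. Compound 12 is reduced with i-Bu2AlH (THF, −78 °C) to 3-[3-(3-methylbut-2-en-1-yl)-4-(prop-2-en-1-yloxy)phenyl]propanal F7. Aryllithium 13 should add to this aldehyde at −78 °C to give 1-(5,7-difluoro-2,2-dimethylchroman-6-yl)-3-[3-(3-methylbut-2-en-1-yl)-4-(prop-2-en-1-yloxy)phenyl]propan-1-ol F8 (racemic). Dess–Martin periodinane (NaHCO3, CH2Cl2) should oxidise it to 15.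

Further compounds
F1 | step 1 | 2-methyl-4-(2,4,6-trifluorophenyl)but-1-ene | C=C(C)CCc1c(F)cc(F)cc1F
F2 | step 1 | 2-methyl-4-(2,4,6-trifluorophenyl)butan-2-ol | CC(C)(O)CCc1c(F)cc(F)cc1F
F3 | step 7 | 5,7-difluoro-2,2-dimethylchromane-6-carbaldehyde | O=Cc1c(F)cc2c(c1F)CCC(C)(C)O2
F4 | step 7 | 2,2-dimethyl-5,7-bis(prop-2-en-1-yloxy)chromane-6-carbaldehyde | O=Cc1c(OCC=C)cc2c(c1OCC=C)CCC(C)(C)O2
F5 | step 7 | methyl 3-[2,2-dimethyl-5,7-bis(prop-2-en-1-yloxy)chroman-6-yl]-3-hydroxy-2-{[3-(3-methylbut-2-en-1-yl)-4-(prop-2-en-1-yloxy)phenyl]methyl}propanoate (diastereomer mixture) | COC(=O)C(Cc1ccc(OCC=C)c(CC=C(C)C)c1)C(O)c1c(OCC=C)cc2c(c1OCC=C)CCC(C)(C)O2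
F6 | step 7 | methyl 3-[2,2-dimethyl-5,7-bis(prop-2-en-1-yloxy)chroman-6-yl]-3-oxo-2-{[3-(3-methylbut-2-en-1-yl)-4-(prop-2-en-1-yloxy)phenyl]methyl}propanoate (racemic) | COC(=O)C(Cc1ccc(OCC=C)c(CC=C(C)C)c1)C(=O)c1c(OCC=C)cc2c(c1OCC=C)CCC(C)(C)O2
F7 | step 6 | 3-[3-(3-methylbut-2-en-1-yl)-4-(prop-2-en-1-yloxy)phenyl]propanal | O=CCCc1ccc(OCC=C)c(CC=C(C)C)c1
F8 | step 6 | 1-(5,7-difluoro-2,2-dimethylchroman-6-yl)-3-[3-(3-methylbut-2-en-1-yl)-4-(prop-2-en-1-yloxy)phenyl]propan-1-ol (racemic) | CC(C)=CCc1cc(CCC(O)c2c(F)cc3c(c2F)CCC(C)(C)O3)ccc1OCC=C
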